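## Retrosynthetic overview

- **Feature:** in the 2,3-dihydrobenzofuran core (benzene ring A, dihydrofuran ring B), the ether bond O1–C7a and the bridge carbon on C7 sit on adjacent carbons of ring A. C7 has the C6 oxygen on its other side. This is the nucleophile/electrophile 1,2-addition pattern of a C7–C7a aryne polarised by the C6 oxygen.
- **Endgame:** removal of two methoxymethyl (MOM) ethers; the C7–CH2–C3' bond by reductive alkylation of pyranone ring C with a C7 aldehyde; the C5 acetyl group by lithiation between the two MOM ethers.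
- **Key disconnection:** O1–C7a and C7–CHO are made in one operation from an (R)-configured bromoaryl allylic carbinol (aryne formation, alkoxide closure, DMF trapping).
- **Carbinol:** it carries the only stereocentre (C2). It comes from an asymmetric Nozaki–Hiyama–Kishi coupling of an arylacetaldehyde (from 5-bromoresorcinol) with the kinetic enol triflate of 6-methylhept-5-en-2-one.
- **Ring order:** ring A is bought, ring C is built separately from methyl 3-oxopentanoate, and ring B is closed in the key step. MOM is used on the phenols instead of methyl because a late boron trihalide demethylation would open the allylic O1–C2 bond and add to the alkenes.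

Key step: step 8

Assumption: the (4S) sulfonamide ligand is taken to direct the alkenyl group to the Si face of the arylacetaldehyde. The sense is to be checked by Mosher ester analysis of the carbinol, and the (4R) ligand from (R)-valinol is used if it proves opposite.

## Route

Step 1
Reactants: 1 5-bromobenzene-1,3-diol
Product: 3 2-bromo-4,6-dihydroxybenzaldehyde, via aryl iminium chloride 2 (not isolated)
Conditions: POCl3 (1.5 equiv), DMF, 0 °C to rt; then H2O, 50 °C
Reagents that add atoms: N,N-dimethylformamide, CN(C)C=O; water, O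
Why: Vilsmeier–Haack formylation, in which the chloroiminium ion attacks the carbon ortho to one hydroxyl and para to the other (next to bromine) rather than the crowded carbon between the two hydroxyls, as with other 5-substituted resorcinols, and water then hydrolyses 2.

Step 2
Reactants: 3 2-bromo-4,6-dihydroxybenzaldehyde
Product: 4 2-bromo-4,6-bis(methoxymethoxy)benzaldehyde
Conditions: MOMCl (3 equiv), i-Pr2NEt (4 equiv), DMF, 0 °C to rt
Reagents that add atoms: chloromethyl methyl ether, COCCl
Why: Williamson-type O-alkylation of both phenols, with excess reagent to cover the hydrogen-bonded ortho hydroxyl, giving acetal ethers that tolerate lithium amides, acidify and polarise the ring as methyl ethers do, and leave at the end under mild protic acid.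

Step 3
Reactants: 4 2-bromo-4,6-bis(methoxymethoxy)benzaldehyde
Product: 5 1-bromo-2-ethenyl-3,5-bis(methoxymethoxy)benzene
Conditions: Ph3PCH3Br, KOt-Bu, THF, 0 °C; then 4, 0 °C to rt
Reagents that add atoms: methyltriphenylphosphonium bromide, C[P+](c1ccccc1)(c1ccccc1)c1ccccc1.[Br-]
Why: Wittig methylenation of a non-enolisable aldehyde with a preformed ylide, which leaves the aryl bromide and the acetals untouched.

Step 4
Reactants: 5 1-bromo-2-ethenyl-3,5-bis(methoxymethoxy)benzene
Product: 7 2-[2-bromo-4,6-bis(methoxymethoxy)phenyl]ethan-1-ol, via B-alkyl borabicyclononane 6 (not isolated)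
Conditions: 9-BBN, THF, 0 to 50 °C; then NaOH, H2O2, 0 °C to rt
Reagents that add atoms: hydrogen peroxide, OO
Why: Hydroboration–oxidation, in which the bulky borane places boron on the terminal styrene carbon (anti-Markovnikov) and alkaline peroxide converts the C–B bond of 6 into C–OH without touching the aryl bromide.

Step 5
Reactants: 7 2-[2-bromo-4,6-bis(methoxymethoxy)phenyl]ethan-1-ol
Product: 8 2-[2-bromo-4,6-bis(methoxymethoxy)phenyl]acetaldehyde
Conditions: Dess–Martin periodinane, CH2Cl2, 0 °C to rt
Reagents that add atoms: none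
Why: Dess–Martin oxidation stops at the aldehyde under nearly neutral conditions, which suits an enolisable arylacetaldehyde that is to be used directly in step 7.

Step 6
Reactants: 9 6-methylhept-5-en-2-one
Product: 11 6-methylhepta-1,5-dien-2-yl trifluoromethanesulfonate, via kinetic lithium enolate 10 (not isolated)
Conditions: LiN(i-Pr)2, THF, −78 °C; then PhNTf2, −78 to 0 °C
Reagents that add atoms: N-phenylbis(trifluoromethanesulfonimide), O=S(=O)(N(c1ccccc1)S(=O)(=O)C(F)(F)F)C(F)(F)F
Why: Kinetic enolisation of a methyl ketone by a hindered lithium amide at low temperature occurs at the methyl group, and O-sulfonylation of 10 fixes the terminal enol triflate.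

Step 7
Reactants: 8 2-[2-bromo-4,6-bis(methoxymethoxy)phenyl]acetaldehyde; 11 6-methylhepta-1,5-dien-2-yl trifluoromethanesulfonate
Product: 13 (2R)-1-[2-bromo-4,6-bis(methoxymethoxy)phenyl]-7-methyl-3-methylideneoct-6-en-2-ol, via alkenylchromium dichloride 12 (not isolated)
Conditions: CrCl2 (3 equiv), N-{2-[(4S)-4-isopropyl-4,5-dihydro-1,3-oxazol-2-yl]-6-methylphenyl}methanesulfonamide (3.3 equiv), Et3N (3.3 equiv), NiCl2 (2 mol %), THF, rt
Reagents that add atoms: none
Why: Asymmetric Nozaki–Hiyama–Kishi reaction, in which zerovalent nickel inserts into the alkenyl C–OTf bond faster than into the hindered, electron-rich aryl bromide, transmetalation gives 12, and its chiral sulfonamide–oxazoline ligand sphere directs addition to the Si face of the aldehyde, setting the (R) carbinol centre (future C2) without enolising 8.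

Step 8
Reactants: 13 (2R)-1-[2-bromo-4,6-bis(methoxymethoxy)phenyl]-7-methyl-3-methylideneoct-6-en-2-ol
Product: 17 (2R)-4,6-bis(methoxymethoxy)-2-(6-methylhepta-1,5-dien-2-yl)-2,3-dihydro-1-benzofuran-7-carbaldehyde, via aryne alkoxide 14 (not isolated), via C7 aryllithium 15 (not isolated), via dimethylamino alkoxide 16 (not isolated)
Conditions: lithium 2,2,6,6-tetramethylpiperidide (LiTMP, 2.3 equiv, from 2,2,6,6-tetramethylpiperidine and n-BuLi), THF, −78 to −20 °C; then DMF (5 equiv), −78 to 0 °C; H2O
Reagents that add atoms: N,N-dimethylformamide, CN(C)C=O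
Why: The first equivalent of LiTMP makes the lithium alkoxide, the second removes the ring proton between bromine and a methoxymethoxy group (the future C7), and the ortho-bromoaryllithium loses LiBr on warming to give the C7–C7a aryne 14. The alkoxide oxygen adds to C7a and closes ring B by 5-exo-dig attack (O1–C7a), and the resulting aryllithium 15 adds to DMF to give 16, which releases the aldehyde (C7–CHO) only on aqueous work-up. The closest known reaction type is the ring closure of tethered oxygen, nitrogen or sulfur anions onto arynes generated from haloarenes with lithium bases, followed by electrophilic quenching of the aryllithium that results. No stereocentre is created, because the C2–O bond of the carbinol is never broken and the (R) configuration of 13 passes unchanged into 17. Two selectivities are needed: metalation at C7 rather than C5, which rests on the stronger acidification by bromine plus oxygen and on the fact that only the C7 anion is drained irreversibly by LiBr loss while a C5 anion can be returned by proton exchange with the free amine, and oxygen attack at C7a rather than C7, which the two-carbon tether enforces and the inductive pull of the C6 oxygen reinforces. The bulk of the amide keeps it from adding to the aryne, the anion between O1 and the C6 oxygen is stabilised enough to persist beside the free amine, and limiting the base to about 2.3 equiv avoids a second metalation at C5.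

Step 9
Reactants: 17 (2R)-4,6-bis(methoxymethoxy)-2-(6-methylhepta-1,5-dien-2-yl)-2,3-dihydro-1-benzofuran-7-carbaldehyde
Product: 21 (2R)-5-acetyl-4,6-bis(methoxymethoxy)-2-(6-methylhepta-1,5-dien-2-yl)-2,3-dihydro-1-benzofuran-7-carbaldehyde, via piperazinyl alkoxide 18 (not isolated), via C5 aryllithium 19 (not isolated), via double tetrahedral adduct 20 (not isolated)
Conditions: lithium 4-methylpiperazin-1-ide (1.1 equiv, from 1-methylpiperazine and n-BuLi), THF, −78 to −20 °C; n-BuLi (1.5 equiv), −20 to 0 °C; MeC(O)N(OMe)Me (3 equiv), −78 to 0 °C; H2O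
Reagents that add atoms: N-methoxy-N-methylacetamide, CON(C)C(C)=O
Why: Directed ortho-metalation of an aromatic aldehyde masked in the flask as its α-amino alkoxide: the lithium amide adds to the formyl group to give 18 (hemiaminal centre uncontrolled and lost on work-up), n-BuLi removes the only remaining ring proton (C5–H between the two MOM ethers), and 19 acylates the Weinreb amide through chelated adduct 20, so ketone and aldehyde appear together on quenching while the alkenes, which electrophilic halogenation would endanger, stay inert.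

Step 10
Reactants: 22 methyl 3-oxopentanoate; 23 N-methoxy-N-methylpropanamide
Product: 26 methyl 4-methyl-3,5-dioxoheptanoate, via dilithium dienolate 24 (not isolated), via tetrahedral adduct 25 (not isolated)
Conditions: LiN(i-Pr)2 (2.1 equiv), THF, −78 to 0 °C; then 23, −78 to 0 °C; aq. HCl
Reagents that add atoms: none
Why: γ-Acylation of a β-keto ester dianion, in which the more reactive terminal carbanion of 24 attacks the Weinreb amide and the stable adduct 25 keeps the acidic product from quenching unreacted dianion; the C4 centre of 26 is racemic, labile and removed in step 11.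

Step 11
Reactants: 26 methyl 4-methyl-3,5-dioxoheptanoate
Product: 27 6-ethyl-4-hydroxy-5-methyl-2H-pyran-2-one
Conditions: DBU, toluene, 80 °C; then aq. HCl
Reagents that add atoms: none
Why: Base-induced lactonisation of a 3,5-dioxo ester, in which the C5 enolate oxygen attacks the ester, methanol leaves, and tautomerisation gives the 4-hydroxy-2-pyranone (ring C).

Step 12
Reactants: 21 (2R)-5-acetyl-4,6-bis(methoxymethoxy)-2-(6-methylhepta-1,5-dien-2-yl)-2,3-dihydro-1-benzofuran-7-carbaldehyde; 27 6-ethyl-4-hydroxy-5-methyl-2H-pyran-2-one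
Product: 29 3-{[(2R)-5-acetyl-4,6-bis(methoxymethoxy)-2-(6-methylhepta-1,5-dien-2-yl)-2,3-dihydro-1-benzofuran-7-yl]methyl}-6-ethyl-4-hydroxy-5-methyl-2H-pyran-2-one, via alkylidene pyrandione 28 (not isolated)
Conditions: L-proline (20 mol %), Hantzsch ester (diethyl 2,6-dimethyl-1,4-dihydropyridine-3,5-dicarboxylate, 1.1 equiv), EtOH, rt to 40 °C
Reagents that add atoms: none
Why: Organocatalytic three-component reductive alkylation (Knoevenagel condensation followed by transfer hydrogenation), in which the proline iminium of the aldehyde condenses with C3 of the pyranone and the Hantzsch ester delivers hydride to 28 before a second pyranone can add, while the hindered aryl methyl ketone, the isolated alkenes and C2 are not touched.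

Step 13
Reactants: 29 3-{[(2R)-5-acetyl-4,6-bis(methoxymethoxy)-2-(6-methylhepta-1,5-dien-2-yl)-2,3-dihydro-1-benzofuran-7-yl]methyl}-6-ethyl-4-hydroxy-5-methyl-2H-pyran-2-one
Product: 30 3-{[(2R)-5-acetyl-4,6-dihydroxy-2-(6-methylhepta-1,5-dien-2-yl)-2,3-dihydro-1-benzofuran-7-yl]methyl}-6-ethyl-4-hydroxy-5-methyl-2H-pyran-2-one
Conditions: HCl (cat.), MeOH, rt to 40 °C
Reagents that add atoms: none
Why: Acid-catalysed acetal exchange, in which both MOM ethers flank the acetyl carbonyl and are therefore especially labile, so catalytic acid in methanol should suffice, and under these conditions the two alkenes and the allylic O1–C2 bond (and with it the stereocentre) should persist.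

## Compound list

1 | 5-bromobenzene-1,3-diol | Oc1cc(O)cc(Br)c1 | starting material
2 | [(2-bromo-4,6-dihydroxyphenyl)methylidene]dimethylammonium chloride | C[N+](C)=Cc1c(Br)cc(O)cc1O.[Cl-] | intermediate
3 | 2-bromo-4,6-dihydroxybenzaldehyde | O=Cc1c(Br)cc(O)cc1O | intermediate
4 | 2-bromo-4,6-bis(methoxymethoxy)benzaldehyde | O=Cc1c(Br)cc(OCOC)cc1OCOC | intermediate
5 | 1-bromo-2-ethenyl-3,5-bis(methoxymethoxy)benzene | C=Cc1c(Br)cc(OCOC)cc1OCOC | intermediate
6 | 9-{2-[2-bromo-4,6-bis(methoxymethoxy)phenyl]ethyl}-9-borabicyclo[3.3.1]nonane | COCOc1cc(Br)c(CCB2C3CCCC2CCC3)c(OCOC)c1 | intermediate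
7 | 2-[2-bromo-4,6-bis(methoxymethoxy)phenyl]ethan-1-ol | OCCc1c(Br)cc(OCOC)cc1OCOC | intermediate
8 | 2-[2-bromo-4,6-bis(methoxymethoxy)phenyl]acetaldehyde | O=CCc1c(Br)cc(OCOC)cc1OCOC | intermediate
9 | 6-methylhept-5-en-2-one | CC(=O)CCC=C(C)C | starting material
10 | lithium 6-methylhepta-1,5-dien-2-olate | C=C([O-])CCC=C(C)C.[Li+] | intermediate
11 | 6-methylhepta-1,5-dien-2-yl trifluoromethanesulfonate | C=C(CCC=C(C)C)OS(=O)(=O)C(F)(F)F | intermediate
12 | (6-methylhepta-1,5-dien-2-yl)chromium dichloride, drawn without the sulfonamide ligand | C=C(CCC=C(C)C)[Cr](Cl)Cl | intermediate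
13 | (2R)-1-[2-bromo-4,6-bis(methoxymethoxy)phenyl]-7-methyl-3-methylideneoct-6-en-2-ol | C=C(CCC=C(C)C)[C@H](O)Cc1c(Br)cc(OCOC)cc1OCOC | intermediate
14 | lithium (2R)-1-[2,3-didehydro-4,6-bis(methoxymethoxy)phenyl]-7-methyl-3-methylideneoct-6-en-2-olate | C=C(CCC=C(C)C)[C@H]([O-])CC1=C(OCOC)C=C(OCOC)C#C1.[Li+] | intermediate
15 | [(2R)-4,6-bis(methoxymethoxy)-2-(6-methylhepta-1,5-dien-2-yl)-2,3-dihydro-1-benzofuran-7-yl]lithium | C=C(CCC=C(C)C)[C@H]1Cc2c(OCOC)cc(OCOC)c([Li])c2O1 | intermediate
16 | lithium (dimethylamino)[(2R)-4,6-bis(methoxymethoxy)-2-(6-methylhepta-1,5-dien-2-yl)-2,3-dihydro-1-benzofuran-7-yl]methanolate | C=C(CCC=C(C)C)[C@H]1Cc2c(OCOC)cc(OCOC)c(C([O-])N(C)C)c2O1.[Li+] | intermediate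
17 | (2R)-4,6-bis(methoxymethoxy)-2-(6-methylhepta-1,5-dien-2-yl)-2,3-dihydro-1-benzofuran-7-carbaldehyde | C=C(CCC=C(C)C)[C@H]1Cc2c(OCOC)cc(OCOC)c(C=O)c2O1 | intermediate
18 | lithium [(2R)-4,6-bis(methoxymethoxy)-2-(6-methylhepta-1,5-dien-2-yl)-2,3-dihydro-1-benzofuran-7-yl](4-methylpiperazin-1-yl)methanolate | C=C(CCC=C(C)C)[C@H]1Cc2c(OCOC)cc(OCOC)c(C([O-])N3CCN(C)CC3)c2O1.[Li+] | intermediate
19 | 5-lithio derivative of 18 | C=C(CCC=C(C)C)[C@H]1Cc2c(OCOC)c([Li])c(OCOC)c(C([O-])N3CCN(C)CC3)c2O1.[Li+] | intermediate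
20 | dilithium bis-alkoxide from 19 and N-methoxy-N-methylacetamide (C5 1-[methoxy(methyl)amino]ethan-1-olate, C7 (4-methylpiperazin-1-yl)methanolate) | C=C(CCC=C(C)C)[C@H]1Cc2c(OCOC)c(C(C)([O-])N(C)OC)c(OCOC)c(C([O-])N3CCN(C)CC3)c2O1.[Li+].[Li+] | intermediate
21 | (2R)-5-acetyl-4,6-bis(methoxymethoxy)-2-(6-methylhepta-1,5-dien-2-yl)-2,3-dihydro-1-benzofuran-7-carbaldehyde | C=C(CCC=C(C)C)[C@H]1Cc2c(OCOC)c(C(C)=O)c(OCOC)c(C=O)c2O1 | intermediate
22 | methyl 3-oxopentanoate | CCC(=O)CC(=O)OC | starting material
23 | N-methoxy-N-methylpropanamide | CCC(=O)N(C)OC | starting material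
24 | dilithium 1-methoxypenta-1,3-diene-1,3-diolate | CC=C([O-])C=C([O-])OC.[Li+].[Li+] | intermediate
25 | dilithium salt (C5 alkoxide, C2–C3 enolate) of methyl 5-hydroxy-5-[methoxy(methyl)amino]-4-methyl-3-oxoheptanoate | CCC([O-])(N(C)OC)C(C)C([O-])=CC(=O)OC.[Li+].[Li+] | intermediate
26 | methyl 4-methyl-3,5-dioxoheptanoate (racemic at C4) | CCC(=O)C(C)C(=O)CC(=O)OC | intermediate
27 | 6-ethyl-4-hydroxy-5-methyl-2H-pyran-2-one | CCc1oc(=O)cc(O)c1C | intermediate
28 | 3-{[(2R)-5-acetyl-4,6-bis(methoxymethoxy)-2-(6-methylhepta-1,5-dien-2-yl)-2,3-dihydro-1-benzofuran-7-yl]methylidene}-6-ethyl-5-methyl-2H-pyran-2,4(3H)-dione | C=C(CCC=C(C)C)[C@H]1Cc2c(OCOC)c(C(C)=O)c(OCOC)c(C=C3C(=O)OC(CC)=C(C)C3=O)c2O1 | intermediate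
29 | 3-{[(2R)-5-acetyl-4,6-bis(methoxymethoxy)-2-(6-methylhepta-1,5-dien-2-yl)-2,3-dihydro-1-benzofuran-7-yl]methyl}-6-ethyl-4-hydroxy-5-methyl-2H-pyran-2-one | C=C(CCC=C(C)C)[C@H]1Cc2c(OCOC)c(C(C)=O)c(OCOC)c(Cc3c(O)c(C)c(CC)oc3=O)c2O1 | intermediate
30 | 3-{[(2R)-5-acetyl-4,6-dihydroxy-2-(6-methylhepta-1,5-dien-2-yl)-2,3-dihydro-1-benzofuran-7-yl]methyl}-6-ethyl-4-hydroxy-5-methyl-2H-pyran-2-one | C=C(CCC=C(C)C)[C@H]1Cc2c(O)c(C(C)=O)c(O)c(Cc3c(O)c(C)c(CC)oc3=O)c2O1 | target

## Step count and risks

Total step count: 13.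
Longest linear sequence: 10 steps (1, 2, 3, 4, 5, 7, 8, 9, 12, 13).

**Step 8 (key step).**
- What may go wrong: competing metalation at C5, proton transfer to the C7 anion before formylation, or capture of the aryne by the amide base.
- The fallback sets out from 13. An intramolecular Buchwald–Hartwig etherification (Pd(OAc)2, 2-(di-tert-butylphosphino)-1,1'-binaphthyl, Cs2CO3, toluene, 70 °C) closes ring B without an aryne and with retention at the carbinol carbon. It gives (2R)-4,6-bis(methoxymethoxy)-2-(6-methylhepta-1,5-dien-2-yl)-2,3-dihydro-1-benzofuran F1.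
- n-BuLi lithiates F1 between the two acetal ethers (C5), where both can chelate lithium. N-methoxy-N-methylacetamide then gives 1-[(2R)-4,6-bis(methoxymethoxy)-2-(6-methylhepta-1,5-dien-2-yl)-2,3-dihydro-1-benzofuran-5-yl]ethan-1-one F2.
- Catalytic HCl in methanol frees 1-[(2R)-4,6-dihydroxy-2-(6-methylhepta-1,5-dien-2-yl)-2,3-dihydro-1-benzofuran-5-yl]ethan-1-one F3, whose only open ring position is C7.
- Pyranone 27 and dimethyl(methylidene)ammonium iodide give the Mannich base 3-[(dimethylamino)methyl]-6-ethyl-4-hydroxy-5-methyl-2H-pyran-2-one F4. On warming it loses the amine to give 6-ethyl-5-methyl-3-methylidene-2H-pyran-2,4(3H)-dione F5.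
- C7 of F3 adds to F5, the known way of bridging acylphloroglucinols and 4-hydroxypyranones with a formaldehyde equivalent. The route is rejoined at target 30.

**Step 9.**
- What may go wrong: incomplete masking of the doubly ortho-substituted aldehyde, which would let butyllithium add to the carbonyl group, and enolisation of the Weinreb amide by the hindered aryllithium, which would return unacylated material.
- The fallback sets out from 17. NaBH4 in methanol gives [(2R)-4,6-bis(methoxymethoxy)-2-(6-methylhepta-1,5-dien-2-yl)-2,3-dihydro-1-benzofuran-7-yl]methanol F6.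
- Double deprotonation with n-BuLi (2.2 equiv; O–H, then C5–H) and addition to acetaldehyde gives 1-[(2R)-7-(hydroxymethyl)-4,6-bis(methoxymethoxy)-2-(6-methylhepta-1,5-dien-2-yl)-2,3-dihydro-1-benzofuran-5-yl]ethan-1-ol F7, with an uncontrolled new carbinol centre.
- Dess–Martin oxidation of both benzylic alcohols erases that centre and rejoins the route at 21.

**Step 7.**
- What may go wrong: poor facial selectivity on an unbranched arylacetaldehyde.
- The fallback sets out from 8 and 11. Ligand-free coupling (CrCl2, NiCl2, DMF) gives racemic 1-[2-bromo-4,6-bis(methoxymethoxy)phenyl]-7-methyl-3-methylideneoct-6-en-2-ol F8.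
- Dess–Martin oxidation gives 1-[2-bromo-4,6-bis(methoxymethoxy)phenyl]-7-methyl-3-methylideneoct-6-en-2-one F9, which is used directly.
- Corey–Bakshi–Shibata reduction follows, with (S)-1-methyl-3,3-diphenyltetrahydro-1H,3H-pyrrolo[1,2-c][1,3,2]oxazaborole and catecholborane in toluene at −78 °C. It should give the (R) alcohol, provided the branched alkenyl group acts as the larger substituent. The route is rejoined at 13.

## Further compounds

F1 | step 8 | (2R)-4,6-bis(methoxymethoxy)-2-(6-methylhepta-1,5-dien-2-yl)-2,3-dihydro-1-benzofuran | C=C(CCC=C(C)C)[C@H]1Cc2c(OCOC)cc(OCOC)cc2O1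
F2 | step 8 | 1-[(2R)-4,6-bis(methoxymethoxy)-2-(6-methylhepta-1,5-dien-2-yl)-2,3-dihydro-1-benzofuran-5-yl]ethan-1-one | C=C(CCC=C(C)C)[C@H]1Cc2c(OCOC)c(C(C)=O)c(OCOC)cc2O1
F3 | step 8 | 1-[(2R)-4,6-dihydroxy-2-(6-methylhepta-1,5-dien-2-yl)-2,3-dihydro-1-benzofuran-5-yl]ethan-1-one | C=C(CCC=C(C)C)[C@H]1Cc2c(O)c(C(C)=O)c(O)cc2O1
F4 | step 8 | 3-[(dimethylamino)methyl]-6-ethyl-4-hydroxy-5-methyl-2H-pyran-2-one | CCc1oc(=O)c(CN(C)C)c(O)c1C
F5 | step 8 | 6-ethyl-5-methyl-3-methylidene-2H-pyran-2,4(3H)-dione | C=C1C(=O)OC(CC)=C(C)C1=O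
F6 | step 9 | [(2R)-4,6-bis(methoxymethoxy)-2-(6-methylhepta-1,5-dien-2-yl)-2,3-dihydro-1-benzofuran-7-yl]methanol | C=C(CCC=C(C)C)[C@H]1Cc2c(OCOC)cc(OCOC)c(CO)c2O1
F7 | step 9 | 1-[(2R)-7-(hydroxymethyl)-4,6-bis(methoxymethoxy)-2-(6-methylhepta-1,5-dien-2-yl)-2,3-dihydro-1-benzofuran-5-yl]ethan-1-ol | C=C(CCC=C(C)C)[C@H]1Cc2c(OCOC)c(C(C)O)c(OCOC)c(CO)c2O1
F8 | step 7 | racemic 1-[2-bromo-4,6-bis(methoxymethoxy)phenyl]-7-methyl-3-methylideneoct-6-en-2-ol | C=C(CCC=C(C)C)C(O)Cc1c(Br)cc(OCOC)cc1OCOC
F9 | step 7 | 1-[2-bromo-4,6-bis(methoxymethoxy)phenyl]-7-methyl-3-methylideneoct-6-en-2-one | C=C(CCC=C(C)C)C(=O)Cc1c(Br)cc(OCOC)cc1OCOC
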